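**Retrosynthetic overview**
- Isovalerylalkannin ⇒ (S)-aryl carbinyl isovalerate on a 1,4,5,8-tetrakis(methoxymethoxy)naphthalene, by oxidation with tetravalent cerium and acid removal of the last two MOM groups; the ester ⇒ the (S)-alcohol + isovaleric anhydride.
- (S)-alcohol ⇒ three components in one flask: lithiated tetra-MOM naphthalene, vinylboronic pinacol ester and 2-methylprop-1-enyl triflate. The ring C2–C1′ bond forms by a 1,2-shift of the naphthyl group from boron to carbon, C2′–C3′ by reductive elimination at palladium, and C1′–O by oxidation of C–B.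
- Enabling feature: C1′ sits between ring carbon C2 and a CH2 (C2′) that carries the sp2 carbon C3′ of the C3′=C4′ alkene, an aryl–CH(O)–CH2–alkenyl triad. In addition, C2, C3, C6 and C7 of the tetra-O-protected naphthalene are equivalent and each ortho to oxygen, and naphthazarin tautomerism lets rings A and B exchange roles, so either ring may be the one oxidised.
- No ring is built: both rings come from commercial naphthazarin (reduction, fourfold MOM protection).

Key step: step 4

Assumption: the (Rp,Rp) enantiomer of the MandyPhos ligand is taken to deliver the (S)-boronate in the 1,2-aryl shift; this sense is not certain, and if the opposite is found the (Sp,Sp) ligand is used instead.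

**Step 1**
Reactants: 1 naphthazarin (5,8-dihydroxy-1,4-naphthoquinone)
Product: 2 2,3-dihydronaphthazarin (5,8-dihydroxy-2,3-dihydronaphthalene-1,4-dione)
Conditions: Na2S2O4, EtOAc/H2O, 25 °C, N2
Reagents that add atoms: none
Why: Dithionite reduction of a quinone to its hydroquinone, which for naphthazarin should settle as the stable diketo tautomer 2, a storage form of 1,4,5,8-tetrahydroxynaphthalene.

**Step 2**
Reactants: 2 2,3-dihydronaphthazarin
Product: 3 1,4,5,8-tetrakis(methoxymethoxy)naphthalene
Conditions: NaH (4.5 equiv), MOMCl (4.5 equiv), DMF, 0 → 25 °C, Ar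
Reagents that add atoms: chloromethyl methyl ether, COCCl
Why: Williamson-type O-alkylation, in which NaH enolises 2 to the aromatic naphthalene tetraolate whose hard oxygen centres should be alkylated four times by the hard electrophile MOMCl with air excluded.

**Step 3**
Reactants: 4 isobutyraldehyde (2-methylpropanal)
Product: 5 2-methylprop-1-en-1-yl trifluoromethanesulfonate
Conditions: Tf2O, 2,6-di-tert-butyl-4-methylpyridine, CH2Cl2, 0 → 40 °C
Reagents that add atoms: trifluoromethanesulfonic anhydride, O=S(=O)(OS(=O)(=O)C(F)(F)F)C(F)(F)F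
Why: Enol triflate formation from an enolisable aldehyde (O-triflation, then loss of the α-hydrogen to the hindered non-nucleophilic pyridine); the gem-dimethyl terminus allows only one alkene isomer.

**Step 4**
Reactants: 3 1,4,5,8-tetrakis(methoxymethoxy)naphthalene; 6 vinylboronic acid pinacol ester (4,4,5,5-tetramethyl-2-vinyl-1,3,2-dioxaborolane); 5 2-methylprop-1-en-1-yl trifluoromethanesulfonate
Product: 10 (S)-4-methyl-1-[1,4,5,8-tetrakis(methoxymethoxy)naphthalen-2-yl]pent-3-en-1-ol, via aryllithium 7 (not isolated), via boron ate complex 8 (not isolated), via (S)-boronic ester 9 (not isolated)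
Conditions: n-BuLi (0.95 equiv), THF, 0 °C; 6, 0 → 25 °C; Pd(OAc)2 (2 mol %), (Rp,Rp)-MandyPhos (2.4 mol %), 5 (1.1 equiv), THF, 60 °C; then 3 M NaOH, 30% H2O2, 0 → 25 °C
Reagents that add atoms: hydrogen peroxide, OO
Why: Deprotonation of 3 at one of its four equivalent ring C–H positions (directed ortho-metalation by OMOM) gives 7, which adds to the boron of 6 to form ate complex 8; zerovalent palladium inserts into the C–O bond of triflate 5, the cationic alkenyl divalent palladium binds the vinyl group of 8 and triggers a 1,2-shift of the naphthyl group from boron to the α-carbon anti to palladium (creating the ring C2–C1′ bond and the stereocentre), reductive elimination joins C2′ to C3′ to give 9, and the C–B bond is then oxidised to C–OH. The closest known reaction type is the palladium-catalysed enantioselective conjunctive cross-coupling of aryllithium-derived vinylboron ate complexes with aryl or alkenyl triflates (metal-induced 1,2-metalate rearrangement), followed by boronate oxidation. No ring is closed. The C1′ stereocentre is controlled by the chiral ferrocenyl bisphosphine on palladium, which selects the enantioface of the boron-bound vinyl group in the migration step, and the (S) configuration of 9 passes into 10 because the oxidation is stereoretentive. The step needs the conjunctive pathway to win over direct Suzuki–Miyaura transfer and β-hydride elimination, which halide-free conditions (lithiation by deprotonation, triflate leaving group) and the wide-bite-angle bisphosphine should secure, and it needs a single lithiation site, which the symmetry of 3 secures.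

**Step 5**
Reactants: 10 (S)-4-methyl-1-[1,4,5,8-tetrakis(methoxymethoxy)naphthalen-2-yl]pent-3-en-1-ol
Product: 11 (S)-4-methyl-1-[1,4,5,8-tetrakis(methoxymethoxy)naphthalen-2-yl]pent-3-en-1-yl 3-methylbutanoate
Conditions: isovaleric anhydride, Et3N, DMAP (cat.), CH2Cl2, 0 → 25 °C
Reagents that add atoms: isovaleric anhydride, CC(C)CC(=O)OC(=O)CC(C)C
Why: DMAP-catalysed acylation (nucleophilic catalysis through the acylpyridinium ion) of the secondary alcohol under basic conditions, so the C1′–O bond is never broken and the (S) centre is kept.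

**Step 6**
Reactants: 11 (S)-4-methyl-1-[1,4,5,8-tetrakis(methoxymethoxy)naphthalen-2-yl]pent-3-en-1-yl 3-methylbutanoate
Product: 14 isovalerylalkannin, via 2-alkyl quinone 12 (not isolated), via 6-alkyl quinone 13 (not isolated)
Conditions: (NH4)2Ce(NO3)6 (2.1 equiv), MeCN/H2O, 0 °C; then 2 M HCl, 25 °C
Reagents that add atoms: water, O
Why: Oxidative dealkylation of a p-dialkoxyarene by tetravalent cerium should give a quinone in either ring (12 or 13, formed side by side), and acid hydrolysis of the two remaining peri MOM acetals funnels both to the same naphthazarin because its two rings exchange roles by proton tautomerism, while the C1′–O bond stays intact.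

**Compound list**
1 | naphthazarin (5,8-dihydroxy-1,4-naphthoquinone) | O=C1C=CC(=O)c2c(O)ccc(O)c12 | starting material
2 | 2,3-dihydronaphthazarin | O=C1CCC(=O)c2c(O)ccc(O)c12 | intermediate
3 | 1,4,5,8-tetrakis(methoxymethoxy)naphthalene | COCOc1ccc(OCOC)c2c(OCOC)ccc(OCOC)c12 | intermediate
4 | isobutyraldehyde | CC(C)C=O | starting material
5 | 2-methylprop-1-en-1-yl trifluoromethanesulfonate | CC(C)=COS(=O)(=O)C(F)(F)F | intermediate
6 | vinylboronic acid pinacol ester | C=CB1OC(C)(C)C(C)(C)O1 | starting material
7 | 2-lithio-1,4,5,8-tetrakis(methoxymethoxy)naphthalene | [Li]c1cc(OCOC)c2c(OCOC)ccc(OCOC)c2c1OCOC | intermediate (not isolated)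
8 | lithium [1,4,5,8-tetrakis(methoxymethoxy)naphthalen-2-yl](vinyl)(pinacolato)borate | [Li+].C=C[B-]1(OC(C)(C)C(C)(C)O1)c1cc(OCOC)c2c(OCOC)ccc(OCOC)c2c1OCOC | intermediate (not isolated)
9 | (S)-2-{4-methyl-1-[1,4,5,8-tetrakis(methoxymethoxy)naphthalen-2-yl]pent-3-en-1-yl}-4,4,5,5-tetramethyl-1,3,2-dioxaborolane | CC(C)=CC[C@H](B1OC(C)(C)C(C)(C)O1)c1cc(OCOC)c2c(OCOC)ccc(OCOC)c2c1OCOC | intermediate (not isolated)
10 | (S)-4-methyl-1-[1,4,5,8-tetrakis(methoxymethoxy)naphthalen-2-yl]pent-3-en-1-ol | CC(C)=CC[C@H](O)c1cc(OCOC)c2c(OCOC)ccc(OCOC)c2c1OCOC | intermediate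
11 | (S)-4-methyl-1-[1,4,5,8-tetrakis(methoxymethoxy)naphthalen-2-yl]pent-3-en-1-yl 3-methylbutanoate | CC(C)=CC[C@H](OC(=O)CC(C)C)c1cc(OCOC)c2c(OCOC)ccc(OCOC)c2c1OCOC | intermediate
12 | (S)-1-[5,8-bis(methoxymethoxy)-1,4-dioxo-1,4-dihydronaphthalen-2-yl]-4-methylpent-3-en-1-yl 3-methylbutanoate | CC(C)=CC[C@H](OC(=O)CC(C)C)C1=CC(=O)c2c(OCOC)ccc(OCOC)c2C1=O | intermediate (not isolated)
13 | (S)-1-[1,4-bis(methoxymethoxy)-5,8-dioxo-5,8-dihydronaphthalen-2-yl]-4-methylpent-3-en-1-yl 3-methylbutanoate (ring regioisomer of 12) | CC(C)=CC[C@H](OC(=O)CC(C)C)c1cc(OCOC)c2C(=O)C=CC(=O)c2c1OCOC | intermediate (not isolated)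
14 | isovalerylalkannin, (S) | CC(C)=CC[C@H](OC(=O)CC(C)C)C1=CC(=O)c2c(O)ccc(O)c2C1=O | target

**Totals**
Total step count: 6. Longest linear sequence: 5 steps (steps 1, 2, 4, 5, 6).

**Steps most likely to fail**

Step 4. The 1,2-shift may lose to direct cross-coupling of the ate complex or to β-hydride elimination, and the ortho-alkoxy, peri-crowded naphthyl group may migrate with poor enantiofacial discrimination. Fallback: setting out from 3, the aryllithium 7 is generated as before and acylated (THF, −78 °C, Weinreb ketone synthesis) with N-methoxy-N,4-dimethylpent-3-enamide F1, itself prepared from commercial 4-methylpent-3-enoic acid with MeNHOMe·HCl, EDC·HCl and Et3N in CH2Cl2. This should give 4-methyl-1-[1,4,5,8-tetrakis(methoxymethoxy)naphthalen-2-yl]pent-3-en-1-one F2. Reduction of F2 with (−)-B-chlorodiisopinocampheylborane (THF, −25 °C; the aryl group acts as the large group and should give the (S) carbinol) rejoins the route at 10.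

Step 6. The isovalerate may be lost or shifted, either by ionisation at the electron-rich benzylic carbon before the ring is oxidised or by acid hydrolysis during MOM cleavage. Fallback: setting out from 10, the free alcohol is unmasked first with the same (NH4)2Ce(NO3)6 then HCl sequence. This passes through (S)-2-(1-hydroxy-4-methylpent-3-en-1-yl)-5,8-bis(methoxymethoxy)-1,4-naphthoquinone F3 and its ring regioisomer (S)-6-(1-hydroxy-4-methylpent-3-en-1-yl)-5,8-bis(methoxymethoxy)-1,4-naphthoquinone F4 to alkannin F5. The ester is then put on last with isovaleric acid, DCC and DMAP in CH2Cl2 at 0 °C; this should acylate only the side-chain hydroxyl, because the two peri hydroxyls are locked in hydrogen bonds to the quinone carbonyls. The fallback comes back to the route at 14.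

Step 2. The electron-rich naphthalene polyanion may re-oxidise in air and the fourfold alkylation may stop at mixed MOM ethers. Fallback: setting out from 1, reductive acetylation (Zn, Ac2O, NaOAc, 60 °C) should give the air-stable, crystallisable 1,4,5,8-tetraacetoxynaphthalene F6. Its four acetates are then exchanged in one flask, under argon and without aqueous handling (NaOMe, DMF, 0 °C; then MOMCl), through the sodium naphtholates, coming back to the route at 3.

**Further compounds**
F1 | step 4 | N-methoxy-N,4-dimethylpent-3-enamide | CON(C)C(=O)CC=C(C)C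
F2 | step 4 | 4-methyl-1-[1,4,5,8-tetrakis(methoxymethoxy)naphthalen-2-yl]pent-3-en-1-one | CC(C)=CCC(=O)c1cc(OCOC)c2c(OCOC)ccc(OCOC)c2c1OCOC
F3 | step 6 | (S)-2-(1-hydroxy-4-methylpent-3-en-1-yl)-5,8-bis(methoxymethoxy)-1,4-naphthoquinone | CC(C)=CC[C@H](O)C1=CC(=O)c2c(OCOC)ccc(OCOC)c2C1=O
F4 | step 6 | (S)-6-(1-hydroxy-4-methylpent-3-en-1-yl)-5,8-bis(methoxymethoxy)-1,4-naphthoquinone | CC(C)=CC[C@H](O)c1cc(OCOC)c2C(=O)C=CC(=O)c2c1OCOC
F5 | step 6 | alkannin, (S) | CC(C)=CC[C@H](O)C1=CC(=O)c2c(O)ccc(O)c2C1=O
F6 | step 2 | 1,4,5,8-tetraacetoxynaphthalene | CC(=O)Oc1ccc(OC(C)=O)c2c(OC(C)=O)ccc(OC(C)=O)c12
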